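**Strategy.** The route rests on cutting ring B of the spiro[5.5]undecane (C1 carbinol, C3 CMeCl, C4 CHBr, C6 spiro) at C3–C4 and C1–C6. One BF3-mediated operation joins a ring-A acetaldehyde acetal and a 4-oxobut-1-en-2-yl trifluoroborate: alkenyl transfer to the oxocarbenium carbon makes C3–C4, then the freed aldehyde closes ring B by a carbonyl-ene reaction on the tetrasubstituted ring-A alkene. The step exploits the homoallylic alcohol array C1(OH)–C6–C7=C8: it creates the carbinol, the spiro centre and the C7–C10 bromodiene together. Hydride transposition of the C4 ether (giving C3 methyl and C3=C4) and anti bromochlorination finish the target.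

Key step: step 8

Locants throughout: spiro[5.5]undecane numbering, ring B = C1–C6, ring A = C6–C11 (C7 C–Me, C10 C–Br, C11 CMe2).

Assumption: the (4R,6R)-acetal is taken to open with the facial sense that gives the (4R)-ether in 14; should the opposite sense be found, the (2S,4S)-diol would be used in step 4.

**Step 1**
Reactants: 1 2,2-dimethylcyclohexane-1,3-dione
Product: 2 3-bromo-2,2-dimethylcyclohex-3-en-1-one
Conditions: (PhO)3P (1.1 equiv), Br2 (1.1 equiv), Et3N, CH2Cl2, −60 °C to reflux
Reagents that add atoms: bromine, BrBr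
Why: Halogenation of an enolisable ketone through its enol phosphonium salt should convert one carbonyl of the symmetric dione into the alkenyl bromide, the quaternary carbon allowing enolisation only toward CH2.

**Step 2**
Reactants: 2 3-bromo-2,2-dimethylcyclohex-3-en-1-one
Product: 3 3-bromo-2,2,6-trimethylcyclohex-3-en-1-one (racemic)
Conditions: LiN(i-Pr)2, THF, −78 °C; MeI, −78 → 0 °C
Reagents that add atoms: iodomethane, CI
Why: Enolate alkylation at the only enolisable α-carbon; the new stereocentre is removed again in step 3.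

**Step 3**
Reactants: 3 3-bromo-2,2,6-trimethylcyclohex-3-en-1-one
Product: 4 5-bromo-2,6,6-trimethylcyclohexa-1,4-dien-1-yl trifluoromethanesulfonate
Conditions: KN(SiMe3)2, THF, −78 °C; PhNTf2, −78 → 0 °C
Reagents that add atoms: N-phenylbis(trifluoromethanesulfonimide), O=S(=O)(N(c1ccccc1)S(=O)(=O)C(F)(F)F)C(F)(F)F
Why: O-Triflation of the only possible enolate should give the tetrasubstituted enol triflate and with it the skipped 1,4-diene of ring A.

**Step 4**
Reactants: 5 2-bromo-1,1-diethoxyethane; 6 (2R,4R)-pentane-2,4-diol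
Product: 7 (4R,6R)-2-(bromomethyl)-4,6-dimethyl-1,3-dioxane
Conditions: p-TsOH (cat.), toluene, 80 °C, ethanol distilled off
Reagents that add atoms: none
Why: Acid-catalysed transacetalisation driven by removal of ethanol; the C2-symmetric diol leaves the acetal carbon non-stereogenic.

**Step 5**
Reactants: 7 (4R,6R)-2-(bromomethyl)-4,6-dimethyl-1,3-dioxane; 4 5-bromo-2,6,6-trimethylcyclohexa-1,4-dien-1-yl trifluoromethanesulfonate
Product: 9 (4R,6R)-2-[(5-bromo-2,6,6-trimethylcyclohexa-1,4-dien-1-yl)methyl]-4,6-dimethyl-1,3-dioxane, via alkylzinc bromide 8 (not isolated)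
Conditions: 7, Zn dust, LiCl, THF, 40 °C; then 4, Pd(PPh3)4 (5 mol %), THF/NMP, 25 → 50 °C
Reagents that add atoms: none
Why: Zinc insertion followed by Negishi coupling; in the presence of LiCl, zerovalent palladium should insert into the C–OTf bond faster than into the hindered alkenyl C–Br bond.

**Step 6**
Reactants: 10 3-bromobut-3-en-1-ol
Product: 12 potassium trifluoro(4-hydroxybut-1-en-2-yl)borate, via pinacol boronate 11 (not isolated)
Conditions: B2pin2, PdCl2(PPh3)2 (3 mol %), PPh3, KOPh, toluene, 50 °C; then KHF2, MeOH/H2O, 25 °C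
Reagents that add atoms: bis(pinacolato)diboron, CC1(C)OB(OC1(C)C)B1OC(C)(C)C(C)(C)O1; potassium hydrogen difluoride, [K+].F.[F-]
Why: Miyaura borylation of the 2-bromoalkene, then fluoride exchange to the bench-stable trifluoroborate.

**Step 7**
Reactants: 12 potassium trifluoro(4-hydroxybut-1-en-2-yl)borate
Product: 13 potassium trifluoro(4-oxobut-1-en-2-yl)borate
Conditions: Dess–Martin periodinane, NaHCO3, MeCN, 0 → 25 °C; used crude
Reagents that add atoms: none
Why: Dess–Martin oxidation of the primary alcohol; trifluoroborates tolerate this neutral oxidant, and the β,γ-unsaturated aldehyde is used at once to avoid conjugation.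

**Step 8**
Reactants: 9 (4R,6R)-2-[(5-bromo-2,6,6-trimethylcyclohexa-1,4-dien-1-yl)methyl]-4,6-dimethyl-1,3-dioxane; 13 potassium trifluoro(4-oxobut-1-en-2-yl)borate
Product: 15 (1S,4R,6R)-10-bromo-4-{[(2R,4R)-4-hydroxypentan-2-yl]oxy}-7,11,11-trimethyl-3-methylidenespiro[5.5]undeca-7,9-dien-1-ol, via aldehyde 14 (not isolated)
Conditions: BF3·OEt2 (4 equiv), CH2Cl2/MeCN, −40 → 0 °C; aq. NaHCO3
Reagents that add atoms: none
Why: Proposed new method: BF3 turns 13 into the alkenyldifluoroborane and ionises the dioxane of 9; the alkenyl group passes from boron to the oxocarbenium carbon at its boron-bearing carbon (bond C3–C4, giving 14), and the BF3-bound aldehyde of 14 then adds to the tetrasubstituted C6=C7 alkene with transfer of the doubly allylic C8–H to oxygen (bond C1–C6), which also creates the conjugated C7=C8/C9=C10 bromodiene. The closest known reaction types are the BF3-mediated coupling of potassium alkenyltrifluoroborates with acetals, the diastereoselective opening of C2-symmetric pentane-2,4-diol acetals by π-nucleophiles, and the Lewis-acid type 1 carbonyl-ene cyclisation (citronellal to isopulegol); running them in one flask and using a chiral acetal with a trifluoroborate are new. Ring B closes as a six-membered ring through a chair-like transition state in which C1 attacks the alkene carbon that carries the tether (six- rather than seven-membered closure). The C4 configuration should be set by the acetal auxiliary (alkenyl delivered anti to the breaking C–O bond) and relays to C1 and C6: with the C4 ether, the aldehyde oxygen and the C7 branch of the alkene all equatorial, the hydroxyl ends trans to C7 and cis to C11. The step needs activation of the acetal before the aldehyde (the trifluoroborate does not add to aldehydes) and an ene reaction faster than conjugation of the β,γ-unsaturated aldehyde, which low temperature should secure.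

**Step 9**
Reactants: 15 (1S,4R,6R)-10-bromo-4-{[(2R,4R)-4-hydroxypentan-2-yl]oxy}-7,11,11-trimethyl-3-methylidenespiro[5.5]undeca-7,9-dien-1-ol
Product: 16 (1S,6R)-10-bromo-3,7,11,11-tetramethylspiro[5.5]undeca-3,7,9-trien-1-ol
Conditions: Et3SiH (5 equiv), Me3SiOTf (4 equiv), CH2Cl2, −78 → −20 °C; then K2CO3, MeOH
Reagents that add atoms: none
Why: Ionic hydrogenolysis with allylic transposition: ionisation of the allylic C4–O bond should give a 2-substituted allyl cation that takes hydride at its CH2 terminus, forming the C3 methyl and the ring C3=C4 alkene, while the neopentyl C1–O bond does not ionise.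

**Step 10**
Reactants: 16 (1S,6R)-10-bromo-3,7,11,11-tetramethylspiro[5.5]undeca-3,7,9-trien-1-ol
Product: 17 (1S,3S,4S,6R)-4,10-dibromo-3-chloro-3,7,11,11-tetramethylspiro[5.5]undeca-7,9-dien-1-ol
Conditions: NBS (1.05 equiv), Et4NCl (2 equiv), CH2Cl2, −78 → −40 °C
Reagents that add atoms: N-bromosuccinimide, O=C1CCC(=O)N1Br; tetraethylammonium chloride, CC[N+](CC)(CC)CC.[Cl-]
Why: Anti bromochlorination: the bromonium ion is expected on the face syn to the C1 hydroxyl (hydrogen-bond-guided delivery, the other face screened at C4 by the C7 branch) and chloride should open it at the tertiary C3 (Markovnikov), giving 3S,4S; the ring-A diene is deactivated by bromine and flanked by two quaternary carbons.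

**Compound list**
1 | 2,2-dimethylcyclohexane-1,3-dione | O=C1CCCC(=O)C1(C)C | starting material
2 | 3-bromo-2,2-dimethylcyclohex-3-en-1-one | O=C1CCC=C(Br)C1(C)C | intermediate
3 | 3-bromo-2,2,6-trimethylcyclohex-3-en-1-one (racemic) | CC1CC=C(Br)C(C)(C)C1=O | intermediate
4 | 5-bromo-2,6,6-trimethylcyclohexa-1,4-dien-1-yl trifluoromethanesulfonate | CC1=C(OS(=O)(=O)C(F)(F)F)C(C)(C)C(Br)=CC1 | intermediate
5 | 2-bromo-1,1-diethoxyethane | CCOC(CBr)OCC | starting material
6 | (2R,4R)-pentane-2,4-diol | C[C@@H](O)C[C@@H](C)O | starting material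
7 | (4R,6R)-2-(bromomethyl)-4,6-dimethyl-1,3-dioxane | BrCC1O[C@H](C)C[C@@H](C)O1 | intermediate
8 | {[(4R,6R)-4,6-dimethyl-1,3-dioxan-2-yl]methyl}zinc bromide | Br[Zn]CC1O[C@H](C)C[C@@H](C)O1 | intermediate
9 | (4R,6R)-2-[(5-bromo-2,6,6-trimethylcyclohexa-1,4-dien-1-yl)methyl]-4,6-dimethyl-1,3-dioxane | CC1=C(CC2O[C@H](C)C[C@@H](C)O2)C(C)(C)C(Br)=CC1 | intermediate
10 | 3-bromobut-3-en-1-ol | OCCC(Br)=C | starting material
11 | 3-(4,4,5,5-tetramethyl-1,3,2-dioxaborolan-2-yl)but-3-en-1-ol | OCCC(=C)B1OC(C)(C)C(C)(C)O1 | intermediate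
12 | potassium trifluoro(4-hydroxybut-1-en-2-yl)borate | OCCC(=C)[B-](F)(F)F.[K+] | intermediate
13 | potassium trifluoro(4-oxobut-1-en-2-yl)borate | O=CCC(=C)[B-](F)(F)F.[K+] | intermediate
14 | (4R)-5-(5-bromo-2,6,6-trimethylcyclohexa-1,4-dien-1-yl)-4-{[(2R,4R)-4-hydroxypentan-2-yl]oxy}-3-methylidenepentanal | CC1=C(C[C@@H](O[C@H](C)C[C@@H](C)O)C(=C)CC=O)C(C)(C)C(Br)=CC1 | intermediate
15 | (1S,4R,6R)-10-bromo-4-{[(2R,4R)-4-hydroxypentan-2-yl]oxy}-7,11,11-trimethyl-3-methylidenespiro[5.5]undeca-7,9-dien-1-ol | CC1=CC=C(Br)C(C)(C)[C@@]12C[C@@H](O[C@H](C)C[C@@H](C)O)C(=C)C[C@@H]2O | intermediate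
16 | (1S,6R)-10-bromo-3,7,11,11-tetramethylspiro[5.5]undeca-3,7,9-trien-1-ol | CC1=CC=C(Br)C(C)(C)[C@@]12CC=C(C)C[C@@H]2O | intermediate
17 | (1S,3S,4S,6R)-4,10-dibromo-3-chloro-3,7,11,11-tetramethylspiro[5.5]undeca-7,9-dien-1-ol | CC1=CC=C(Br)C(C)(C)[C@@]12C[C@H](Br)[C@@](C)(Cl)C[C@@H]2O | target

Total step count: 10. Longest linear sequence: 7 steps (1, 2, 3, 5, 8, 9, 10).

**Steps most likely to fail**

1. Step 8 (new method). The dioxane may ionise too slowly, so that the β,γ-unsaturated aldehyde of 13 conjugates or oligomerises first. Alkenyl transfer may show poor facial control. The ene closure may go through the wrong chair (C1 or C6 epimers) or stop after the first bond. Fallback with known chemistry, the two bonds made in separate steps, setting out from 9. Aqueous acid hydrolysis of the acetal should give 2-(5-bromo-2,6,6-trimethylcyclohexa-1,4-dien-1-yl)acetaldehyde F1. A catalytic asymmetric Nozaki–Hiyama–Kishi reaction (CrCl2, NiCl2, chiral sulfonamide ligand, Mn, Me3SiCl) with 2-iodo-4,4-dimethoxybut-1-ene should give (2R)-1-(5-bromo-2,6,6-trimethylcyclohexa-1,4-dien-1-yl)-5,5-dimethoxy-3-methylidenepentan-2-ol F2, the alkenyl iodide reacting ahead of the hindered ring bromide. Silylation (t-BuMe2SiOTf, 2,6-lutidine) should give tert-butyl{[(2R)-1-(5-bromo-2,6,6-trimethylcyclohexa-1,4-dien-1-yl)-5,5-dimethoxy-3-methylidenepentan-2-yl]oxy}dimethylsilane F3. LiBF4 in wet MeCN should free (4R)-5-(5-bromo-2,6,6-trimethylcyclohexa-1,4-dien-1-yl)-4-[(tert-butyldimethylsilyl)oxy]-3-methylidenepentanal F4. Me2AlCl-promoted carbonyl-ene cyclisation should give (1S,4R,6R)-10-bromo-4-[(tert-butyldimethylsilyl)oxy]-7,11,11-trimethyl-3-methylidenespiro[5.5]undeca-7,9-dien-1-ol F5. F5 takes the place of 15 in step 9 and the fallback returns to the route at 16.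

2. Step 10. The bromonium ion may form on the wrong alkene face (trans-diaxial opening would lead to the 3R,4R isomer), or the halogen may attack the ring-A diene.

3. Step 9. Ionisation of the secondary allylic ether may be sluggish, hydride may enter at C4 to leave the exocyclic alkene, or the acid may isomerise the ring-A diene. Fallback setting out from 15: Dess–Martin oxidation of both secondary alcohols should give (4R,6R)-10-bromo-7,11,11-trimethyl-3-methylidene-4-{[(2R)-4-oxopentan-2-yl]oxy}spiro[5.5]undeca-7,9-dien-1-one F6. K2CO3 in MeOH should remove the auxiliary by β-elimination to give (4R,6R)-10-bromo-4-hydroxy-7,11,11-trimethyl-3-methylidenespiro[5.5]undeca-7,9-dien-1-one F7. Reductive 1,3-transposition through the allylic diazene (2-nitrobenzenesulfonylhydrazide, PPh3, diethyl azodicarboxylate) should give (6R)-10-bromo-3,7,11,11-tetramethylspiro[5.5]undeca-3,7,9-trien-1-one F8. Reduction with LiBH(s-Bu)3 from the less hindered face should give the axial alcohol and return to the route at 16.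

**Further compounds**
F1 | step 8 | 2-(5-bromo-2,6,6-trimethylcyclohexa-1,4-dien-1-yl)acetaldehyde | O=CCC1=C(C)CC=C(Br)C1(C)C
F2 | step 8 | (2R)-1-(5-bromo-2,6,6-trimethylcyclohexa-1,4-dien-1-yl)-5,5-dimethoxy-3-methylidenepentan-2-ol | CC1=C(C[C@@H](O)C(=C)CC(OC)OC)C(C)(C)C(Br)=CC1
F3 | step 8 | tert-butyl{[(2R)-1-(5-bromo-2,6,6-trimethylcyclohexa-1,4-dien-1-yl)-5,5-dimethoxy-3-methylidenepentan-2-yl]oxy}dimethylsilane | CC1=C(C[C@@H](O[Si](C)(C)C(C)(C)C)C(=C)CC(OC)OC)C(C)(C)C(Br)=CC1
F4 | step 8 | (4R)-5-(5-bromo-2,6,6-trimethylcyclohexa-1,4-dien-1-yl)-4-[(tert-butyldimethylsilyl)oxy]-3-methylidenepentanal | CC1=C(C[C@@H](O[Si](C)(C)C(C)(C)C)C(=C)CC=O)C(C)(C)C(Br)=CC1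
F5 | step 8 | (1S,4R,6R)-10-bromo-4-[(tert-butyldimethylsilyl)oxy]-7,11,11-trimethyl-3-methylidenespiro[5.5]undeca-7,9-dien-1-ol | CC1=CC=C(Br)C(C)(C)[C@@]12C[C@@H](O[Si](C)(C)C(C)(C)C)C(=C)C[C@@H]2O
F6 | step 9 | (4R,6R)-10-bromo-7,11,11-trimethyl-3-methylidene-4-{[(2R)-4-oxopentan-2-yl]oxy}spiro[5.5]undeca-7,9-dien-1-one | CC1=CC=C(Br)C(C)(C)[C@@]12C[C@@H](O[C@H](C)CC(C)=O)C(=C)CC2=O
F7 | step 9 | (4R,6R)-10-bromo-4-hydroxy-7,11,11-trimethyl-3-methylidenespiro[5.5]undeca-7,9-dien-1-one | CC1=CC=C(Br)C(C)(C)[C@@]12C[C@@H](O)C(=C)CC2=O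
F8 | step 9 | (6R)-10-bromo-3,7,11,11-tetramethylspiro[5.5]undeca-3,7,9-trien-1-one | CC1=CC=C(Br)C(C)(C)[C@@]12CC=C(C)CC2=O
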